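**Strategy.** The tetramer is disconnected at the last interflavan bond, between C4 of ring C of the third unit and C6 of ring A of the fourth. The key step makes this bond and the C4 stereocentre in one convergent Friedel–Crafts alkylation. It exploits two features: C4 is benzylic to a ring A whose O1, O5 and O7 stabilise a cation, and C6 lies between O5 and O7 of the partner. The precursors are a perbenzylated trimer with a 4-(2-ethoxyethoxy) leaving group and every ring A position capped by bromine or carbon, and 8-bromo-tetra-O-benzyl-ent-epicatechin, whose bromine blocks C8.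

Key step: step 11

Remark on the chemistry: the target's descriptors correspond to (2R,3R)-epicatechin units (first and third) alternating with (2S,3S)-ent-epicatechin units (second and fourth), every interflavan bond being 3,4-trans. (+)-Epicatechin, the (2S,3S) enantiomer, is assumed to be commercially available alongside (−)-epicatechin.

**Route**

Step 1
Reactants: 1 (−)-epicatechin
Product: 2 5,7,3',4'-tetra-O-benzyl-(−)-epicatechin (2R,3R; 3-OH free)
Conditions: BnBr (4.4 equiv), K2CO3, DMF, 0 °C to rt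
Reagents that add atoms: benzyl bromide, BrCc1ccccc1
Why: Williamson etherification in which carbonate deprotonates only the four phenols, so the secondary C3 hydroxyl stays free and no stereocentre is touched.

Step 2
Reactants: 2 5,7,3',4'-tetra-O-benzyl-(−)-epicatechin
Product: 3 4β-(2-ethoxyethoxy)-5,7,3',4'-tetra-O-benzyl-(−)-epicatechin (2,3-cis, 3,4-trans)
Conditions: DDQ (2 equiv), 2-ethoxyethanol (excess), CH2Cl2, rt
Reagents that add atoms: 2-ethoxyethanol, CCOCCO
Why: DDQ-mediated oxidative benzylic C–H etherification, in which hydride is abstracted from C4 (activated by O1, O5 and O7 of ring A) and the alcohol adds to the cation on the face opposite to the C3 hydroxyl and C2 aryl group, giving the 3,4-trans ether.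

Step 3
Reactants: 3 4β-(2-ethoxyethoxy)-5,7,3',4'-tetra-O-benzyl-(−)-epicatechin
Product: 4 6,8-dibromo-4β-(2-ethoxyethoxy)-5,7,3',4'-tetra-O-benzyl-(−)-epicatechin
Conditions: NBS (2.2 equiv), CH2Cl2, −40 °C to rt
Reagents that add atoms: N-bromosuccinimide, O=C1CCC(=O)N1Br
Why: Electrophilic aromatic bromination of the two free positions of the phloroglucinol-type ring A (C8, then C6), which is far more electron-rich than the catechol ring B, so that this electrophile can no longer alkylate itself.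

Step 4
Reactants: 5 (+)-epicatechin
Product: 6 5,7,3',4'-tetra-O-benzyl-(+)-epicatechin (2S,3S; 3-OH free)
Conditions: BnBr (4.4 equiv), K2CO3, DMF, 0 °C to rt
Reagents that add atoms: benzyl bromide, BrCc1ccccc1
Why: Williamson etherification of the four phenols as in step 1, with the C3 hydroxyl and both stereocentres untouched.

Step 5
Reactants: 6 5,7,3',4'-tetra-O-benzyl-(+)-epicatechin
Product: 7 8-bromo-5,7,3',4'-tetra-O-benzyl-(+)-epicatechin
Conditions: NBS (1.0 equiv), CH2Cl2, −78 to −20 °C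
Reagents that add atoms: N-bromosuccinimide, O=C1CCC(=O)N1Br
Why: Electrophilic aromatic bromination that is regioselective for C8, the most nucleophilic ring A position of a benzylated flavan-3-ol, leaving C6 as the only free position of ring A.

Step 6
Reactants: 4 6,8-dibromo-4β-(2-ethoxyethoxy)-5,7,3',4'-tetra-O-benzyl-(−)-epicatechin; 7 8-bromo-5,7,3',4'-tetra-O-benzyl-(+)-epicatechin (2.5 equiv)
Product: 8 protected dimer [6,8-dibromo-tetra-O-benzyl-epicatechin]-(4β→6)-[8-bromo-tetra-O-benzyl-ent-epicatechin]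
Conditions: TMSOTf (cat.), 4 Å MS, CH2Cl2, −78 to −30 °C; Et3N quench
Reagents that add atoms: none
Why: Lewis-acid-promoted Friedel–Crafts interflavan coupling in which the C4 cation from 4, unable to attack its own fully substituted ring A, is captured by the only free ring A carbon (C6) of 7 on the face trans to the C3 hydroxyl, setting the 4β (3,4-trans) centre.

Step 7
Reactants: 8 protected dimer
Product: 9 dimer 8 carrying a 4α-(2-ethoxyethoxy) group (trans to the 3-hydroxyl) on its ent-epicatechin unit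
Conditions: DDQ (3 equiv), 2-ethoxyethanol (excess), CH2Cl2, rt
Reagents that add atoms: 2-ethoxyethanol, CCOCCO
Why: DDQ-mediated oxidative C–H etherification at the only benzylic CH2 of the dimer (C4 of the lower unit), the tertiary C4–H of the upper unit being shielded between two fully ortho-substituted rings that cannot become coplanar, with the alcohol adding trans to the C3 hydroxyl.

Step 8
Reactants: 9 4-(2-ethoxyethoxy) dimer; 2 5,7,3',4'-tetra-O-benzyl-(−)-epicatechin (3 equiv)
Product: 10 protected trimer [6,8-dibromo-tetra-O-benzyl-epicatechin]-(4β→6)-[8-bromo-tetra-O-benzyl-ent-epicatechin]-(4α→8)-[tetra-O-benzyl-epicatechin]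
Conditions: TMSOTf (cat.), 4 Å MS, CH2Cl2, −78 to −40 °C; Et3N quench
Reagents that add atoms: none
Why: Friedel–Crafts interflavan coupling in which the C4 cation of the ent-epicatechin unit is captured by C8 of 2, its most nucleophilic ring A carbon, on the face trans to the C3 hydroxyl (4α, 3,4-trans), while 2 has no leaving group and cannot oligomerise.

Step 9
Reactants: 10 protected trimer
Product: 11 trimer 10 with bromine at C6 of its third (epicatechin) unit
Conditions: NBS (1.05 equiv), CH2Cl2, −40 to 0 °C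
Reagents that add atoms: N-bromosuccinimide, O=C1CCC(=O)N1Br
Why: Electrophilic aromatic bromination at the single remaining free carbon of a phloroglucinol-type ring, which removes the last nucleophilic site of the trimer before steps 10 and 11.

Step 10
Reactants: 11 C6-brominated trimer
Product: 12 trimer 11 carrying a 4β-(2-ethoxyethoxy) group (trans to the 3-hydroxyl) on its third unit
Conditions: DDQ (3 equiv), 2-ethoxyethanol (excess), CH2Cl2, rt
Reagents that add atoms: 2-ethoxyethanol, CCOCCO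
Why: DDQ-mediated oxidative C–H etherification at the only benzylic CH2 of the trimer (C4 of the third unit), the cation being trapped by the alcohol trans to the C3 hydroxyl and unable to self-alkylate because no ring A carbon is free.

Step 11
Reactants: 12 4β-(2-ethoxyethoxy) trimer; 7 8-bromo-5,7,3',4'-tetra-O-benzyl-(+)-epicatechin (4 equiv)
Product: 13 protected tetramer, pentabromo-hexadeca-O-benzyl derivative of the target
Conditions: TMSOTf (cat.), 4 Å MS, CH2Cl2, −78 to −30 °C; Et3N quench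
Reagents that add atoms: none
Why: TMSOTf ionises the C4–O bond of ring C of the third unit of 12 to a benzylic cation stabilised by O1 and the 5- and 7-benzyloxy groups of its ring A, and this cation alkylates ring A of 7 in an intermolecular Friedel–Crafts reaction followed by loss of a proton. The closest known reaction type is the Lewis-acid-promoted interflavan coupling of 4-alkoxyflavan electrophiles with benzylated flavan-3-ol nucleophiles, in its halogen-capped variant for 4→6 bonds. No ring is closed. The new stereocentre C4 is under substrate control: the arene adds to the half-chair cation on the face opposite to the C3 hydroxyl and C2 aryl group of the 2,3-cis ring C, which gives the 3,4-trans (4β) bond. The step needs C6 over C8 selectivity in 7, secured by the C8 bromine that leaves C6 between O5 and O7 as the only free ring A carbon, and cross-coupling over self-condensation or over-alkylation, secured because 7 has no leaving group and neither 12 nor the product has an unsubstituted ring A carbon. The free 3-hydroxyls can add to the cation only reversibly, so excess 7 and slow warming should funnel the material to the C–C bonded product.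

Step 12
Reactants: 13 protected tetramer
Product: 14 target
Conditions: H2 (1 atm), Pd(OH)2/C, NaOAc, THF/MeOH/H2O, rt
Reagents that add atoms: none
Why: Catalytic hydrogenolysis cleaves the sixteen benzyl ethers and hydrodehalogenation removes the five aryl bromides in one operation, acetate buffering the HBr so that the acid-labile interflavan bonds and all stereocentres stay intact.

**Compound list**

1 | (−)-epicatechin, (2R,3R) | Oc1cc(O)c2c(c1)O[C@H](c1ccc(O)c(O)c1)[C@H](O)C2 | starting material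
2 | 5,7,3',4'-tetra-O-benzyl-(−)-epicatechin (2R,3R; 3-OH free) | c1ccccc1COc1cc(OCc2ccccc2)c2c(c1)O[C@H](c1ccc(OCc3ccccc3)c(OCc3ccccc3)c1)[C@H](O)C2 | intermediate
3 | 4β-(2-ethoxyethoxy)-5,7,3',4'-tetra-O-benzyl-(−)-epicatechin (2,3-cis, 3,4-trans) | c1ccccc1COc1cc(OCc2ccccc2)c2c(c1)O[C@H](c1ccc(OCc3ccccc3)c(OCc3ccccc3)c1)[C@H](O)[C@H]2OCCOCC | intermediate
4 | 6,8-dibromo-4β-(2-ethoxyethoxy)-5,7,3',4'-tetra-O-benzyl-(−)-epicatechin | c1ccccc1COc1c(Br)c(OCc2ccccc2)c2c(c1Br)O[C@H](c1ccc(OCc3ccccc3)c(OCc3ccccc3)c1)[C@H](O)[C@H]2OCCOCC | intermediate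
5 | (+)-epicatechin (ent-epicatechin), (2S,3S) | Oc1cc(O)c2c(c1)O[C@@H](c1ccc(O)c(O)c1)[C@@H](O)C2 | starting material
6 | 5,7,3',4'-tetra-O-benzyl-(+)-epicatechin (2S,3S; 3-OH free) | c1ccccc1COc1cc(OCc2ccccc2)c2c(c1)O[C@@H](c1ccc(OCc3ccccc3)c(OCc3ccccc3)c1)[C@@H](O)C2 | intermediate
7 | 8-bromo-5,7,3',4'-tetra-O-benzyl-(+)-epicatechin | c1ccccc1COc1cc(OCc2ccccc2)c2c(c1Br)O[C@@H](c1ccc(OCc3ccccc3)c(OCc3ccccc3)c1)[C@@H](O)C2 | intermediate
8 | protected dimer [6,8-dibromo-tetra-O-benzyl-epicatechin]-(4β→6)-[8-bromo-tetra-O-benzyl-ent-epicatechin], both 3-OH free, interflavan bond 3,4-trans | c1ccccc1COc1c(Br)c(OCc2ccccc2)c2c(c1Br)O[C@H](c1ccc(OCc3ccccc3)c(OCc3ccccc3)c1)[C@H](O)[C@H]2c1c(OCc2ccccc2)c(Br)c2c(c1OCc1ccccc1)C[C@H](O)[C@H](c1ccc(OCc3ccccc3)c(OCc3ccccc3)c1)O2 | intermediate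
9 | dimer 8 with a 4α-(2-ethoxyethoxy) group (trans to 3-OH) on the ent-epicatechin unit | c1ccccc1COc1c(Br)c(OCc2ccccc2)c2c(c1Br)O[C@H](c1ccc(OCc3ccccc3)c(OCc3ccccc3)c1)[C@H](O)[C@H]2c1c(OCc2ccccc2)c(Br)c2c(c1OCc1ccccc1)[C@@H](OCCOCC)[C@H](O)[C@H](c1ccc(OCc3ccccc3)c(OCc3ccccc3)c1)O2 | intermediate
10 | protected trimer [6,8-dibromo-tetra-O-benzyl-epicatechin]-(4β→6)-[8-bromo-tetra-O-benzyl-ent-epicatechin]-(4α→8)-[tetra-O-benzyl-epicatechin], all 3-OH free, both interflavan bonds 3,4-trans | c1ccccc1COc1c(Br)c(OCc2ccccc2)c2c(c1Br)O[C@H](c1ccc(OCc3ccccc3)c(OCc3ccccc3)c1)[C@H](O)[C@H]2c1c(OCc2ccccc2)c(Br)c2c(c1OCc1ccccc1)[C@@H](c1c(OCc4ccccc4)cc(OCc4ccccc4)c3c1O[C@H](c1ccc(OCc4ccccc4)c(OCc4ccccc4)c1)[C@H](O)C3)[C@H](O)[C@H](c1ccc(OCc3ccccc3)c(OCc3ccccc3)c1)O2 | intermediate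
11 | trimer 10 with bromine at C6 of the third unit | c1ccccc1COc1c(Br)c(OCc2ccccc2)c2c(c1Br)O[C@H](c1ccc(OCc3ccccc3)c(OCc3ccccc3)c1)[C@H](O)[C@H]2c1c(OCc2ccccc2)c(Br)c2c(c1OCc1ccccc1)[C@@H](c1c(OCc4ccccc4)c(Br)c(OCc4ccccc4)c3c1O[C@H](c1ccc(OCc4ccccc4)c(OCc4ccccc4)c1)[C@H](O)C3)[C@H](O)[C@H](c1ccc(OCc3ccccc3)c(OCc3ccccc3)c1)O2 | intermediate
12 | trimer 11 with a 4β-(2-ethoxyethoxy) group (trans to 3-OH) on the third unit | c1ccccc1COc1c(Br)c(OCc2ccccc2)c2c(c1Br)O[C@H](c1ccc(OCc3ccccc3)c(OCc3ccccc3)c1)[C@H](O)[C@H]2c1c(OCc2ccccc2)c(Br)c2c(c1OCc1ccccc1)[C@@H](c1c(OCc4ccccc4)c(Br)c(OCc4ccccc4)c3c1O[C@H](c1ccc(OCc4ccccc4)c(OCc4ccccc4)c1)[C@H](O)[C@H]3OCCOCC)[C@H](O)[C@H](c1ccc(OCc3ccccc3)c(OCc3ccccc3)c1)O2 | intermediate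
13 | protected tetramer: hexadeca-O-benzyl ether of the target with bromine at C6 and C8 of unit 1, C8 of unit 2, C6 of unit 3 and C8 of unit 4 | c1ccccc1COc1c(Br)c(OCc2ccccc2)c2c(c1Br)O[C@H](c1ccc(OCc3ccccc3)c(OCc3ccccc3)c1)[C@H](O)[C@H]2c1c(OCc2ccccc2)c(Br)c2c(c1OCc1ccccc1)[C@@H](c1c(OCc4ccccc4)c(Br)c(OCc4ccccc4)c3c1O[C@H](c1ccc(OCc4ccccc4)c(OCc4ccccc4)c1)[C@H](O)[C@H]3c1c(OCc4ccccc4)c(Br)c3c(c1OCc1ccccc1)C[C@H](O)[C@H](c1ccc(OCc4ccccc4)c(OCc4ccccc4)c1)O3)[C@H](O)[C@H](c1ccc(OCc3ccccc3)c(OCc3ccccc3)c1)O2 | intermediate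
14 | CNP0120618.2 | Oc1cc(O)c2c(c1)O[C@H](c1ccc(O)c(O)c1)[C@H](O)[C@H]2c1c(O)cc2c(c1O)[C@@H](c1c(O)cc(O)c3c1O[C@H](c1ccc(O)c(O)c1)[C@H](O)[C@H]3c1c(O)cc3c(c1O)C[C@H](O)[C@H](c1ccc(O)c(O)c1)O3)[C@H](O)[C@H](c1ccc(O)c(O)c1)O2 | target

**Totals**

Total step count: 12.
Longest linear sequence: 10 steps (1 → 2 → 3 → 4 → 8 → 9 → 10 → 11 → 12 → 13 → 14).

**Steps most likely to fail**

Step 11 (key step). Capture of the cation by C6 of 7, which is deactivated by the bromine and crowded by two benzyloxy groups, may be slower than loss of the C3 proton or than acid-induced fission of the two existing interflavan bonds. The fallback replaces acid ionisation by thiophilic activation with no free acid present. It sets out from 12: BF3·OEt2 and 2,6-dimethylbenzenethiol (CH2Cl2, −78 °C), where the thiol traps the cation at once, should give the trimer 4β-(2,6-dimethylphenylthio) ether F1. I2 and Ag2O (CH2Cl2, 4 Å MS, −78 to −20 °C) then activate the sulfur of F1 in the presence of a large excess of 7, and the coupling comes back to the route at 13.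

Step 6. Ionisation and capture may both be slow, because the bromines flanking the 5- and 7-benzyloxy groups of 4 twist them out of conjugation and crowd C4 while the nucleophile is itself deactivated; the cation may then decay by elimination. The fallback caps C6 of the upper unit after the coupling instead of before it. It sets out from 3: NBS (1.0 equiv, CH2Cl2, −78 °C) should give 8-bromo-4β-(2-ethoxyethoxy)-5,7,3',4'-tetra-O-benzyl-(−)-epicatechin F2. TMSOTf-promoted coupling of F2 with a large excess of 7, which outcompetes the equally reactive C6 of F2 by concentration, should give the dimer lacking the C6 bromine on its upper unit F3. NBS (1.05 equiv) then brominates the only free ring A carbon of F3, and the route is rejoined at 8.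

Step 10. On the crowded trimer DDQ may abstract hydride unselectively (the tertiary C4–H bonds of the two inner units), over-oxidise, or react too slowly at the brominated third unit. The fallback brings the leaving group in with the third unit, masked as a thioether that is inert to the hard Lewis acid, so that no oligomer has to be oxidised. It sets out from 3 and 9: 3 with 2,6-dimethylbenzenethiol and BF3·OEt2 (CH2Cl2, −78 °C) should give 4β-(2,6-dimethylphenylthio)-5,7,3',4'-tetra-O-benzyl-(−)-epicatechin F4. BF3·OEt2 at −78 °C should then couple 9 with C8 of F4 to give the trimer thioether with free C6 on its third unit F5. I2 and Ag2O with excess 2-ethoxyethanol exchange the thio group of F5 for the alkoxy group, giving the 4β-(2-ethoxyethoxy) trimer with free C6 on its third unit F6. NBS (1.05 equiv) caps C6 of F6, and the route is rejoined at 12, steps 8 to 10 being bypassed.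

**Further compounds**

F1 | step 11 | trimer 12 with the 4β-(2-ethoxyethoxy) group replaced by 4β-(2,6-dimethylphenylthio) | c1ccccc1COc1c(Br)c(OCc2ccccc2)c2c(c1Br)O[C@H](c1ccc(OCc3ccccc3)c(OCc3ccccc3)c1)[C@H](O)[C@H]2c1c(OCc2ccccc2)c(Br)c2c(c1OCc1ccccc1)[C@@H](c1c(OCc4ccccc4)c(Br)c(OCc4ccccc4)c3c1O[C@H](c1ccc(OCc4ccccc4)c(OCc4ccccc4)c1)[C@H](O)[C@H]3Sc1c(C)cccc1C)[C@H](O)[C@H](c1ccc(OCc3ccccc3)c(OCc3ccccc3)c1)O2
F2 | step 6 | 8-bromo-4β-(2-ethoxyethoxy)-5,7,3',4'-tetra-O-benzyl-(−)-epicatechin | c1ccccc1COc1cc(OCc2ccccc2)c2c(c1Br)O[C@H](c1ccc(OCc3ccccc3)c(OCc3ccccc3)c1)[C@H](O)[C@H]2OCCOCC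
F3 | step 6 | protected dimer [8-bromo-tetra-O-benzyl-epicatechin]-(4β→6)-[8-bromo-tetra-O-benzyl-ent-epicatechin], C6–H on the upper unit | c1ccccc1COc1cc(OCc2ccccc2)c2c(c1Br)O[C@H](c1ccc(OCc3ccccc3)c(OCc3ccccc3)c1)[C@H](O)[C@H]2c1c(OCc2ccccc2)c(Br)c2c(c1OCc1ccccc1)C[C@H](O)[C@H](c1ccc(OCc3ccccc3)c(OCc3ccccc3)c1)O2
F4 | step 10 | 4β-(2,6-dimethylphenylthio)-5,7,3',4'-tetra-O-benzyl-(−)-epicatechin (3,4-trans) | c1ccccc1COc1cc(OCc2ccccc2)c2c(c1)O[C@H](c1ccc(OCc3ccccc3)c(OCc3ccccc3)c1)[C@H](O)[C@H]2Sc1c(C)cccc1C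
F5 | step 10 | trimer 10 carrying a 4β-(2,6-dimethylphenylthio) group on its third unit (C6–H free) | c1ccccc1COc1c(Br)c(OCc2ccccc2)c2c(c1Br)O[C@H](c1ccc(OCc3ccccc3)c(OCc3ccccc3)c1)[C@H](O)[C@H]2c1c(OCc2ccccc2)c(Br)c2c(c1OCc1ccccc1)[C@@H](c1c(OCc4ccccc4)cc(OCc4ccccc4)c3c1O[C@H](c1ccc(OCc4ccccc4)c(OCc4ccccc4)c1)[C@H](O)[C@H]3Sc1c(C)cccc1C)[C@H](O)[C@H](c1ccc(OCc3ccccc3)c(OCc3ccccc3)c1)O2
F6 | step 10 | trimer 10 carrying a 4β-(2-ethoxyethoxy) group on its third unit (C6–H free) | c1ccccc1COc1c(Br)c(OCc2ccccc2)c2c(c1Br)O[C@H](c1ccc(OCc3ccccc3)c(OCc3ccccc3)c1)[C@H](O)[C@H]2c1c(OCc2ccccc2)c(Br)c2c(c1OCc1ccccc1)[C@@H](c1c(OCc4ccccc4)cc(OCc4ccccc4)c3c1O[C@H](c1ccc(OCc4ccccc4)c(OCc4ccccc4)c1)[C@H](O)[C@H]3OCCOCC)[C@H](O)[C@H](c1ccc(OCc3ccccc3)c(OCc3ccccc3)c1)O2
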